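Assumption: the target has no stereocentre or other stereogenic element (it is achiral), so the compound as drawn is the only stereoisomer and no step has to set configuration.

**Retrosynthetic overview**
1. Digriseophene A ⇒ its 4',4''-dideoxy dimer, by a late twofold C–H → C–OH conversion at the para position of both outer rings (ring B).
2. Dideoxy dimer ⇒ formaldehyde + two molecules of 4'-deoxygriseophenone C; the CH2 bridge is made while ring B has no phenol, so only ring A can react.
3. 4'-Deoxygriseophenone C ⇒ the symmetric 2,4,6-trihydroxybenzophenone, by selective O-methylation of the 4-OH; this C–O bond fixes the ring A pattern.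
4. Trihydroxybenzophenone ⇒ phloroglucinol + 2-methoxy-6-methylbenzoic acid (Friedel–Crafts acylation; the C3 symmetry removes any regiochemical question).
5. No ring is formed: both benzene rings are bought. Order of events: C-acylation → O-methylation → CH2 bridge → C–O installation on ring B.

**Route**

Step 1
Reactants: 1 phloroglucinol (benzene-1,3,5-triol); 2 2-methoxy-6-methylbenzoic acid
Product: 4 (2-methoxy-6-methylphenyl)(2,4,6-trihydroxyphenyl)methanone, via 2-methoxy-6-methylbenzoyl chloride 3 (not isolated)
Conditions: 2, (COCl)2, cat. DMF, CH2Cl2, rt; evaporate; then 1 (1.5 equiv), AlCl3 (4 equiv), PhNO2, 0 °C → rt; 1 M HCl work-up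
Reagents that add atoms: none
Why: Friedel–Crafts acylation, in which the di-ortho-substituted acid chloride ionises easily to an acylium ion that attacks the carbon of phloroglucinol, whose three ring positions are equivalent so only one mono-ketone can form, and the first acyl group deactivates the ring against a second; no stereocentre is created.

Step 2
Reactants: 4 (2-methoxy-6-methylphenyl)(2,4,6-trihydroxyphenyl)methanone
Product: 5 (2,6-dihydroxy-4-methoxyphenyl)(2-methoxy-6-methylphenyl)methanone (4'-deoxygriseophenone C)
Conditions: Me2SO4 (1.0 equiv), K2CO3 (1.0 equiv), acetone, rt → 40 °C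
Reagents that add atoms: dimethyl sulfate, COS(=O)(=O)OC
Why: Acidity-controlled Williamson-type O-methylation (the cotoin-type monomethylation of phlorobenzophenones), in which the 4-OH para to the carbonyl is the most acidic and least shielded hydroxyl, so one equivalent of base and Me2SO4 alkylates it in preference to the hydrogen-bonded, flanked 2- and 6-OH groups, and ring B has no hydroxyl to compete.

Step 3
Reactants: 5 (2,6-dihydroxy-4-methoxyphenyl)(2-methoxy-6-methylphenyl)methanone (two equivalents)
Product: 7 bis[2,4-dihydroxy-6-methoxy-3-(2-methoxy-6-methylbenzoyl)phenyl]methane, via hydroxymethyl ketone 6 (not isolated)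
Conditions: 37% aq. CH2O (0.5 equiv, slow addition), KOH (20 mol %), MeOH/H2O, 0 °C → rt
Reagents that add atoms: formaldehyde, C=O
Why: Base-catalysed hydroxymethylation (Lederer–Manasse) followed by ortho-quinone-methide formation and capture by a second phenolate, the standard methylene-bisphenol condensation used for acylphloroglucinol dimers; only ring A is a phenolate nucleophile, its two free positions are equivalent, the anisole-type ring B is inert, and a deficit of slowly added CH2O limits oligomers.

Step 4
Reactants: 7 bis[2,4-dihydroxy-6-methoxy-3-(2-methoxy-6-methylbenzoyl)phenyl]methane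
Product: 10 digriseophene A, via tetra-O-Bpin dimer 8 (not isolated), via tetra-O-Bpin bis-C-Bpin dimer 9 (not isolated)
Conditions: [Ir(OMe)(cod)]2 (5 mol %), 4,4'-di-tert-butyl-2,2'-bipyridine (10 mol %), HBpin (4.4 equiv), THF, rt → 50 °C (H2 evolution); then B2pin2 (2.4 equiv), 80 °C, 16 h; then 30% aq. H2O2, NaH2PO4/Na2HPO4 buffer (pH 7), THF/MeOH, 0 °C → rt
Reagents that add atoms: hydrogen peroxide, OO
Why: Proposed new method: a one-pot twofold C–H hydroxylation of an unprotected polyphenol, in which HBpin first caps the four ring A phenols as O–Bpin ethers (H2 loss, boron held by the neighbouring carbonyl), the bulky bipyridine-ligated iridium tris(boryl) catalyst then borylates under steric control the only aryl C–H with no ortho substituent (C4 of each 2-methoxy-6-methylbenzoyl ring; the ring A C–H lies between OMe and OBpin, and the other ring B C–H bonds are ortho to OMe or CH3), and buffered H2O2 turns each C–B bond into the C–O bond by 1,2-aryl shift from boron to oxygen while water removes the O–Bpin caps and the ketones, shielded by four ortho substituents, resist Dakin-type cleavage; the closest known reaction type is the one-pot iridium-catalysed C–H borylation/oxidation of 1,2,3-trisubstituted arenes to phenols with in situ O-borylation of simple phenols, which has not been shown twice over on a free, ketone-chelated hexaoxygenated bis-benzophenone.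

**Compound list**
1 | phloroglucinol (benzene-1,3,5-triol) | Oc1cc(O)cc(O)c1 | starting material
2 | 2-methoxy-6-methylbenzoic acid | COc1cccc(C)c1C(=O)O | starting material
3 | 2-methoxy-6-methylbenzoyl chloride | COc1cccc(C)c1C(=O)Cl | intermediate (not isolated)
4 | (2-methoxy-6-methylphenyl)(2,4,6-trihydroxyphenyl)methanone | COc1cccc(C)c1C(=O)c1c(O)cc(O)cc1O | intermediate
5 | (2,6-dihydroxy-4-methoxyphenyl)(2-methoxy-6-methylphenyl)methanone | COc1cc(O)c(C(=O)c2c(C)cccc2OC)c(O)c1 | intermediate
6 | [2,6-dihydroxy-3-(hydroxymethyl)-4-methoxyphenyl](2-methoxy-6-methylphenyl)methanone | COc1cc(O)c(C(=O)c2c(C)cccc2OC)c(O)c1CO | intermediate (not isolated)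
7 | bis[2,4-dihydroxy-6-methoxy-3-(2-methoxy-6-methylbenzoyl)phenyl]methane | COc1cc(O)c(C(=O)c2c(C)cccc2OC)c(O)c1Cc1c(OC)cc(O)c(C(=O)c2c(C)cccc2OC)c1O | intermediate
8 | bis[6-methoxy-3-(2-methoxy-6-methylbenzoyl)-2,4-bis(4,4,5,5-tetramethyl-1,3,2-dioxaborolan-2-yloxy)phenyl]methane | COc1cc(OB3OC(C)(C)C(C)(C)O3)c(C(=O)c2c(C)cccc2OC)c(OB3OC(C)(C)C(C)(C)O3)c1Cc1c(OC)cc(OB3OC(C)(C)C(C)(C)O3)c(C(=O)c2c(C)cccc2OC)c1OB1OC(C)(C)C(C)(C)O1 | intermediate (not isolated)
9 | bis[6-methoxy-3-[2-methoxy-6-methyl-4-(4,4,5,5-tetramethyl-1,3,2-dioxaborolan-2-yl)benzoyl]-2,4-bis(4,4,5,5-tetramethyl-1,3,2-dioxaborolan-2-yloxy)phenyl]methane | COc1cc(OB3OC(C)(C)C(C)(C)O3)c(C(=O)c2c(C)cc(B4OC(C)(C)C(C)(C)O4)cc2OC)c(OB3OC(C)(C)C(C)(C)O3)c1Cc1c(OC)cc(OB3OC(C)(C)C(C)(C)O3)c(C(=O)c2c(C)cc(B4OC(C)(C)C(C)(C)O4)cc2OC)c1OB1OC(C)(C)C(C)(C)O1 | intermediate (not isolated)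
10 | digriseophene A, bis[2,4-dihydroxy-3-(4-hydroxy-2-methoxy-6-methylbenzoyl)-6-methoxyphenyl]methane | COc1cc(O)c(C(=O)c2c(C)cc(O)cc2OC)c(O)c1Cc1c(OC)cc(O)c(C(=O)c2c(C)cc(O)cc2OC)c1O | target

**Totals**
Total step count: 4. Longest linear sequence: 4 steps (from 1 or 2 to 10).

**Steps most likely to fail, each with one fallback**

Step 4 (the proposed new step). The free, chelating polyphenol may be O-borylated incompletely, may slow the iridium catalyst, or the product may suffer in the oxidation. The fallback uses only known chemistry and replaces the transient boron caps by isolated protecting groups. It sets out from 7. Acetylation (Ac2O, pyridine, DMAP, rt) gives the tetraacetate of 7 F3. This is an ordinary ester-bearing 1,2,3-trisubstituted arene for standard borylation ([Ir(OMe)(cod)]2, 4,4'-di-tert-butyl-2,2'-bipyridine, B2pin2, THF, 80 °C), which gives the isolated bis(pinacol boronate) tetraacetate F4. Buffered H2O2 converts it into the tetraacetate of digriseophene A F5. Methanolysis (K2CO3, MeOH, rt) then removes the four acetates, and the route is rejoined at 10.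

Step 3. Each ring A of 7 still has one nucleophilic C–H, so trimers and higher oligomers compete with the dimer. The fallback separates the two C–C bond formations. It sets out from 5. A Mannich reaction with one equivalent of dimethylmethyleneiminium iodide (CH2Cl2, rt) gives [3-[(dimethylamino)methyl]-2,6-dihydroxy-4-methoxyphenyl](2-methoxy-6-methylphenyl)methanone F2, which is purified. Heating F2 with a further equivalent (or a slight excess) of 5 in dioxane at 100 °C expels dimethylamine and generates the ortho-quinone methide, which 5 captures. No free formaldehyde is ever present, and the route is rejoined at 7.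

Step 1. The hindered aroyl chloride may react sluggishly at carbon, and AlCl3 may cleave the methoxy group ortho to the carbonyl. The fallback unites the fragments through oxygen first and uses no Lewis acid. It sets out from 1 and acid chloride 3. Mono-O-acylation of excess 1 (pyridine, THF/CH2Cl2, 0 °C) gives 3,5-dihydroxyphenyl 2-methoxy-6-methylbenzoate F1. A photo-Fries rearrangement (254 nm, MeOH, rt) then moves the aroyl group to a ring carbon; because the ortho and para positions of this symmetric ester lead to the same trihydroxy ketone, a single product results and the route is rejoined at 4.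

**Further compounds**
F1 | step 1 | 3,5-dihydroxyphenyl 2-methoxy-6-methylbenzoate | COc1cccc(C)c1C(=O)Oc1cc(O)cc(O)c1
F2 | step 3 | [3-[(dimethylamino)methyl]-2,6-dihydroxy-4-methoxyphenyl](2-methoxy-6-methylphenyl)methanone | COc1cc(O)c(C(=O)c2c(C)cccc2OC)c(O)c1CN(C)C
F3 | step 4 | bis[2,4-diacetoxy-6-methoxy-3-(2-methoxy-6-methylbenzoyl)phenyl]methane (tetraacetate of 7) | COc1cc(OC(C)=O)c(C(=O)c2c(C)cccc2OC)c(OC(C)=O)c1Cc1c(OC)cc(OC(C)=O)c(C(=O)c2c(C)cccc2OC)c1OC(C)=O
F4 | step 4 | bis[2,4-diacetoxy-6-methoxy-3-[2-methoxy-6-methyl-4-(4,4,5,5-tetramethyl-1,3,2-dioxaborolan-2-yl)benzoyl]phenyl]methane | COc1cc(OC(C)=O)c(C(=O)c2c(C)cc(B3OC(C)(C)C(C)(C)O3)cc2OC)c(OC(C)=O)c1Cc1c(OC)cc(OC(C)=O)c(C(=O)c2c(C)cc(B3OC(C)(C)C(C)(C)O3)cc2OC)c1OC(C)=O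
F5 | step 4 | bis[2,4-diacetoxy-3-(4-hydroxy-2-methoxy-6-methylbenzoyl)-6-methoxyphenyl]methane (tetraacetate of digriseophene A) | COc1cc(OC(C)=O)c(C(=O)c2c(C)cc(O)cc2OC)c(OC(C)=O)c1Cc1c(OC)cc(OC(C)=O)c(C(=O)c2c(C)cc(O)cc2OC)c1OC(C)=O
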